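The ethers at O5, O5'' and O7 are cut last. Before them go ring C of unit 1 (O1–C2 and C3–aroyl bonds, Baker–Venkataraman logic) and its acetyl bond C4–C4a, and then ring A of unit 1.
Ring A of unit 1 (C4a, C5, C6, C7, C8, C8a) is a phloroglucinol ring with oxygen on C5, C7 and C8a. C6 lies between O5 and O7, para to C8a–O1, and carries C8'' of unit 2, which is the pattern a 2-aryl-3-oxycyclobutenone and an ynol ether deliver.
Ring A is cut at C4a–C8a, C5–C6 and C8–C8a into ethoxyacetylene (C4a, C5) and a cyclobutenone (C6, C7, C8, C8a) with unit 2 as its aryl group. The tetra-ortho-substituted C6–C8'' bond is thus never made by coupling and begins as an unhindered aryl–CH2 bond.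
The cyclobutenone goes back through a ketene/ethoxyacetylene [2+2] to the 8''-acetic acid, and that to the 8-iodide of commercial apigenin trimethyl ether.
Forward order: unit 2 (bought complete), C8'' side chain, four-membered ring, ring A of unit 1, acetyl group, ring C (ring B arrives with 4-methoxybenzoyl chloride), deprotection.
The target has no stereocentre, and the hindered C6–C8'' axis arises racemic in the key step.

Key step: step 7

Assumption: the target string carries no stereodescriptor, so the C6–C8'' axis is taken as racemic and no atroposelective control is sought.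
Notation: positions of unit 2 carry a double prime. Fl stands for the 5,7-dimethoxy-2-(4-methoxyphenyl)-4-oxochromen-8-yl group, which is protected unit 2 bonded through C8''.

Step 1
Reactants: 1 5,7-dimethoxy-2-(4-methoxyphenyl)chromen-4-one (apigenin trimethyl ether)
Product: 2 8-iodo-5,7-dimethoxy-2-(4-methoxyphenyl)chromen-4-one (Fl–I)
Conditions: NIS, CF3CO2H (cat.), MeCN–CH2Cl2, rt, dark
Reagents that add atoms: N-iodosuccinimide, O=C1CCC(=O)N1I
Why: Electrophilic aromatic iodination, in which C8 is the most nucleophilic carbon of a 5,7-dialkoxyflavone (C6 and ring B are less activated), so acid-activated NIS should iodinate once at that position.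

Step 2
Reactants: 2 Fl–I; 3 (2-tert-butoxy-2-oxoethyl)zinc bromide, BrZnCH2CO2t-Bu
Product: 4 tert-butyl 2-Fl-acetate
Conditions: Pd2(dba)3 (cat.), XPhos (cat.), THF, 65 °C
Reagents that add atoms: none
Why: Negishi-type coupling of a Reformatsky reagent (palladium-catalysed ester α-arylation), in which the neutral zinc enolate leaves the chromone carbonyl alone and the bulky biarylphosphine lets zerovalent palladium insert into the di-ortho-substituted iodide and eliminate the product.

Step 3
Reactants: 4 tert-butyl 2-Fl-acetate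
Product: 5 2-Fl-acetic acid
Conditions: CF3CO2H, CH2Cl2, rt
Reagents that add atoms: none
Why: Acidolysis of a tert-butyl ester through the tert-butyl cation, to which the aryl methyl ethers and the chromone are inert at room temperature.

Step 4
Reactants: 5 2-Fl-acetic acid; 6 ethoxyacetylene
Product: 9 4-Fl-3-ethoxycyclobut-2-en-1-one (racemic), via acid chloride 7 (not isolated), via arylketene 8 (not isolated)
Conditions: (COCl)2, Me2NCHO (cat.), CH2Cl2, 0 °C to rt, evaporate; 6 (excess), Et3N (slow addition), CH2Cl2, 0 to 40 °C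
Reagents that add atoms: oxalyl chloride, O=C(Cl)C(=O)Cl (supplies only the chlorine of intermediate 7; nothing from it stays in 9)
Why: Dehydrochlorination of the acid chloride to the arylketene and ketene–ynol ether [2+2] cycloaddition is a standard entry to 3-ethoxycyclobutenones; the unsubstituted alkyne carbon attacks the ketene carbonyl carbon, so ethoxy ends beside the aryl-bearing sp3 carbon, whose uncontrolled (racemic) configuration is erased in step 5.

Step 5
Reactants: 9 4-Fl-3-ethoxycyclobut-2-en-1-one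
Product: 10 2-Fl-3-hydroxycyclobut-2-en-1-one (enol of the 2-arylcyclobutane-1,3-dione)
Conditions: 2 M aq. HCl, THF, rt
Reagents that add atoms: water, O
Why: Acid hydrolysis of a vinylogous ester (addition–elimination of water at C3) gives the cyclobutane-1,3-dione, which rests as its strongly acidic enol and thereby moves the aryl group from the sp3 carbon to the enone α-carbon, as the key step requires.

Step 6
Reactants: 10 2-Fl-3-hydroxycyclobut-2-en-1-one
Product: 11 2-[5,7-dimethoxy-2-(4-methoxyphenyl)-4-oxochromen-8-yl]-3-(triisopropylsilyloxy)cyclobut-2-en-1-one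
Conditions: TIPSOTf, Et3N, CH2Cl2, −78 to 0 °C; quick filtration through Et3N-deactivated silica
Reagents that add atoms: triisopropylsilyl trifluoromethanesulfonate, CC(C)[Si](OS(=O)(=O)C(F)(F)F)(C(C)C)C(C)C
Why: O-silylation of a vinylogous acid, in which the two oxygens of the symmetric dione enolate are equivalent so only one silyl ether can form, and the bulky triisopropylsilyl group makes this vinylogous silyl ester robust enough to handle.

Step 7
Reactants: 11 2-Fl-3-(triisopropylsilyloxy)cyclobut-2-en-1-one; 6 ethoxyacetylene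
Product: 16 8-[2-ethoxy-4-hydroxy-6-(triisopropylsilyloxy)phenyl]-5,7-dimethoxy-2-(4-methoxyphenyl)chromen-4-one, via vinylketene 12 (not isolated), via vinylcyclobutenone 13 (not isolated), via dienylketene 14 (not isolated), via cyclohexadienone 15 (not isolated)
Conditions: 6 (5 equiv, in portions), toluene, sealed tube, 95 °C, then 120 °C
Reagents that add atoms: none
Why: Danheiser benzannulation: heat opens 11 by 4π electrocyclic cleavage of its C1–C4 bond to the aryl(silyloxyvinyl)ketene 12, which adds ethoxyacetylene by [2+2] cycloaddition to give 13; 13 reopens (4π) to dienylketene 14, whose 6π electrocyclisation gives dienone 15, and tautomerisation gives phenol 16. The cascade is established for alkyl- and aryl-substituted cyclobutenones with alkoxy- and silyloxyalkynes, so only the substitution pattern (aryl on C2, silyloxy on C3) is extended here, and a silyl ether was preferred to an alkyl ether because it is the weaker π-donor and stabilises the closed vinylogous ester less. Ring A of unit 1 is closed by the thermal disrotatory 6π electrocyclisation that makes C8–C8a, after the cycloaddition has made C4a–C8a and C5–C6. No stereocentre survives, since the quaternary carbon of 13 (racemic) is lost on ring opening and the hindered biaryl axis of 16 forms as a racemate. The selectivity needed is the orientation of the [2+2] step, and the polarised ynol ether secures it by bonding its CH terminus to the ketene carbonyl carbon, which puts ethoxy on C5 beside the aryl-bearing C6 and the new hydroxyl para to the aryl group; of the two geometries of the dienylketene only the one with the silyloxyvinyl arm cis to the ketene arm can close, and the other should revert to 13. Adding excess ynol ether in portions, below the temperature at which it fragments to ketene and ethylene, should keep 12 from being captured by the phenol already formed.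

Step 8
Reactants: 16 the phenol of step 7; 17 acetic anhydride
Product: 18 8-[3-acetyl-2-ethoxy-4-hydroxy-6-(triisopropylsilyloxy)phenyl]-5,7-dimethoxy-2-(4-methoxyphenyl)chromen-4-one
Conditions: BF3·OEt2, CH2Cl2, 0 °C to rt; then H2O–MeOH
Reagents that add atoms: none
Why: Friedel–Crafts C-acetylation (Fries manifold) of a phloroglucinol diether ortho to its free hydroxyl: the para carbon is blocked and the carbon beside the triisopropylsilyl ether is shielded, so acetyl should enter at C4a beside the ethoxy group, while the Lewis-acid-complexed ring A of unit 2 is deactivated.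

Step 9
Reactants: 18 the o-hydroxyacetophenone of step 8; 19 4-methoxybenzoyl chloride
Product: 20 1-[3-Fl-2-ethoxy-6-hydroxy-4-(triisopropylsilyloxy)phenyl]-3-(4-methoxyphenyl)propane-1,3-dione
Conditions: LiN(SiMe3)2 (3.5 equiv), THF, −78 to −10 °C; 19, −78 °C to rt; aq. HCl
Reagents that add atoms: none
Why: Lithium-enolate variant of the Baker–Venkataraman synthesis, in which the phenoxide–enolate is aroylated on carbon (or on oxygen and then rearranged in the flask) to the same 1,3-diketone, and the hindered amide base at low temperature spares the aryl silyl ether and the chromone of unit 2 that hydroxide would attack.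

Step 10
Reactants: 20 the 1,3-diketone of step 9
Product: 21 5-ethoxy-6-Fl-2-(4-methoxyphenyl)-7-(triisopropylsilyloxy)chromen-4-one
Conditions: p-toluenesulfonic acid monohydrate (cat.), toluene, 90 °C
Reagents that add atoms: none
Why: Acid-catalysed cyclodehydration of an o-hydroxyaryl 1,3-diketone closes ring C of unit 1, and because only the oxygen on C8a is free the 6-linked rather than the 8-linked flavone must result.

Step 11
Reactants: 21 the fully protected biflavone
Product: 22 5-hydroxy-6-[5-hydroxy-7-methoxy-2-(4-methoxyphenyl)-4-oxochromen-8-yl]-2-(4-methoxyphenyl)-7-(triisopropylsilyloxy)chromen-4-one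
Conditions: BCl3 (excess), CH2Cl2, −78 to 0 °C; then H2O
Reagents that add atoms: none
Why: Chelation-directed ether cleavage, in which BCl3 bridges each C4 carbonyl and its peri alkoxy oxygen and chloride removes the alkyl group, so only 5-OEt and 5''-OMe should fall at or below 0 °C while the 7''-methyl ether, both ring B methyl ethers and the silyl ether remain.

Step 12
Reactants: 22 the 7-O-silyl biflavone
Product: 23 5,7-dihydroxy-6-[5-hydroxy-7-methoxy-2-(4-methoxyphenyl)-4-oxochromen-8-yl]-2-(4-methoxyphenyl)chromen-4-one (target CNP0146326.0)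
Conditions: Bu4NF, AcOH, THF, 0 °C
Reagents that add atoms: none
Why: Fluoride-induced cleavage of an aryl silyl ether, driven by Si–F bond formation, with acetic acid buffering so that the polyphenol does not stand as a phenoxide.

Compound list
1 | 5,7-dimethoxy-2-(4-methoxyphenyl)chromen-4-one (apigenin trimethyl ether) | COc1ccc(-c2cc(=O)c3c(OC)cc(OC)cc3o2)cc1 | starting material
2 | 8-iodo-5,7-dimethoxy-2-(4-methoxyphenyl)chromen-4-one | COc1ccc(-c2cc(=O)c3c(OC)cc(OC)c(I)c3o2)cc1 | intermediate
3 | (2-tert-butoxy-2-oxoethyl)zinc bromide | CC(C)(C)OC(=O)C[Zn]Br | starting material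
4 | tert-butyl 2-[5,7-dimethoxy-2-(4-methoxyphenyl)-4-oxochromen-8-yl]acetate | COc1ccc(-c2cc(=O)c3c(OC)cc(OC)c(CC(=O)OC(C)(C)C)c3o2)cc1 | intermediate
5 | 2-[5,7-dimethoxy-2-(4-methoxyphenyl)-4-oxochromen-8-yl]acetic acid | COc1ccc(-c2cc(=O)c3c(OC)cc(OC)c(CC(=O)O)c3o2)cc1 | intermediate
6 | ethoxyacetylene | CCOC#C | starting material
7 | 2-[5,7-dimethoxy-2-(4-methoxyphenyl)-4-oxochromen-8-yl]acetyl chloride | COc1ccc(-c2cc(=O)c3c(OC)cc(OC)c(CC(=O)Cl)c3o2)cc1 | intermediate
8 | 2-[5,7-dimethoxy-2-(4-methoxyphenyl)-4-oxochromen-8-yl]ethen-1-one (arylketene) | COc1ccc(-c2cc(=O)c3c(OC)cc(OC)c(C=C=O)c3o2)cc1 | intermediate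
9 | 4-[5,7-dimethoxy-2-(4-methoxyphenyl)-4-oxochromen-8-yl]-3-ethoxycyclobut-2-en-1-one (racemic) | COc1ccc(-c2cc(=O)c3c(OC)cc(OC)c(C4C(=O)C=C4OCC)c3o2)cc1 | intermediate
10 | 2-[5,7-dimethoxy-2-(4-methoxyphenyl)-4-oxochromen-8-yl]-3-hydroxycyclobut-2-en-1-one | COc1ccc(-c2cc(=O)c3c(OC)cc(OC)c(C4=C(O)CC4=O)c3o2)cc1 | intermediate
11 | 2-[5,7-dimethoxy-2-(4-methoxyphenyl)-4-oxochromen-8-yl]-3-(triisopropylsilyloxy)cyclobut-2-en-1-one | COc1ccc(-c2cc(=O)c3c(OC)cc(OC)c(C4=C(O[Si](C(C)C)(C(C)C)C(C)C)CC4=O)c3o2)cc1 | intermediate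
12 | 2-Fl-3-(triisopropylsilyloxy)buta-1,3-dien-1-one (vinylketene) | COc1ccc(-c2cc(=O)c3c(OC)cc(OC)c(C(=C=O)C(=C)O[Si](C(C)C)(C(C)C)C(C)C)c3o2)cc1 | intermediate
13 | 4-Fl-3-ethoxy-4-[1-(triisopropylsilyloxy)ethenyl]cyclobut-2-en-1-one (racemic) | COc1ccc(-c2cc(=O)c3c(OC)cc(OC)c(C4(C(=C)O[Si](C(C)C)(C(C)C)C(C)C)C(=O)C=C4OCC)c3o2)cc1 | intermediate
14 | 4-Fl-3-ethoxy-5-(triisopropylsilyloxy)hexa-1,3,5-trien-1-one, ketene arm cis to the silyloxyvinyl arm | C=C(O[Si](C(C)C)(C(C)C)C(C)C)/C(c1c(OC)cc(OC)c2c(=O)cc(-c3ccc(OC)cc3)oc12)=C(OCC)\C=C=O | intermediate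
15 | 4-Fl-3-ethoxy-5-(triisopropylsilyloxy)cyclohexa-2,4-dien-1-one | COc1ccc(-c2cc(=O)c3c(OC)cc(OC)c(C4=C(O[Si](C(C)C)(C(C)C)C(C)C)CC(=O)C=C4OCC)c3o2)cc1 | intermediate
16 | 8-[2-ethoxy-4-hydroxy-6-(triisopropylsilyloxy)phenyl]-5,7-dimethoxy-2-(4-methoxyphenyl)chromen-4-one (racemic axis) | CCOc1cc(O)cc(O[Si](C(C)C)(C(C)C)C(C)C)c1-c1c(OC)cc(OC)c2c(=O)cc(-c3ccc(OC)cc3)oc12 | intermediate
17 | acetic anhydride | CC(=O)OC(C)=O | starting material
18 | 8-[3-acetyl-2-ethoxy-4-hydroxy-6-(triisopropylsilyloxy)phenyl]-5,7-dimethoxy-2-(4-methoxyphenyl)chromen-4-one | CCOc1c(C(C)=O)c(O)cc(O[Si](C(C)C)(C(C)C)C(C)C)c1-c1c(OC)cc(OC)c2c(=O)cc(-c3ccc(OC)cc3)oc12 | intermediate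
19 | 4-methoxybenzoyl chloride | COc1ccc(C(=O)Cl)cc1 | starting material
20 | 1-{3-[5,7-dimethoxy-2-(4-methoxyphenyl)-4-oxochromen-8-yl]-2-ethoxy-6-hydroxy-4-(triisopropylsilyloxy)phenyl}-3-(4-methoxyphenyl)propane-1,3-dione | CCOc1c(C(=O)CC(=O)c2ccc(OC)cc2)c(O)cc(O[Si](C(C)C)(C(C)C)C(C)C)c1-c1c(OC)cc(OC)c2c(=O)cc(-c3ccc(OC)cc3)oc12 | intermediate
21 | 6-[5,7-dimethoxy-2-(4-methoxyphenyl)-4-oxochromen-8-yl]-5-ethoxy-2-(4-methoxyphenyl)-7-(triisopropylsilyloxy)chromen-4-one | COc1ccc(-c2cc(=O)c3c(OCC)c(-c4c(OC)cc(OC)c5c(=O)cc(-c6ccc(OC)cc6)oc45)c(O[Si](C(C)C)(C(C)C)C(C)C)cc3o2)cc1 | intermediate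
22 | 5-hydroxy-6-[5-hydroxy-7-methoxy-2-(4-methoxyphenyl)-4-oxochromen-8-yl]-2-(4-methoxyphenyl)-7-(triisopropylsilyloxy)chromen-4-one | COc1ccc(-c2cc(=O)c3c(O)c(-c4c(OC)cc(O)c5c(=O)cc(-c6ccc(OC)cc6)oc45)c(O[Si](C(C)C)(C(C)C)C(C)C)cc3o2)cc1 | intermediate
23 | 5,7-dihydroxy-6-[5-hydroxy-7-methoxy-2-(4-methoxyphenyl)-4-oxochromen-8-yl]-2-(4-methoxyphenyl)chromen-4-one (racemic axis) | COc1ccc(-c2cc(=O)c3c(O)c(-c4c(OC)cc(O)c5c(=O)cc(-c6ccc(OC)cc6)oc45)c(O)cc3o2)cc1 | target

Total step count: 12.
Longest linear sequence: 12 steps (1 to 23). Compounds 3, 6, 17 and 19 are bought.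

Steps most likely to fail

Step 7. Electrocyclic opening of the donor-stabilised four-membered ring may be slower than thermal fragmentation of the ynol ether. Cycloaddition at the hindered ketene carbon may also be sluggish, and the ketene may be captured by the phenol already formed. The fallback gives up ring growth and joins two finished flavones by Suzuki–Miyaura coupling. It sets out from iodide 2, which is borylated (B2pin2, PdCl2(dppf), KOAc, dioxane, 90 °C) to the 8-pinacolboronate of apigenin trimethyl ether F1. In parallel, purchased acacetin F2 is benzylated at its non-chelated 7-hydroxyl (BnBr, K2CO3, acetone, reflux) to 7-O-benzylacacetin F3. F3 is then iodinated at C6 under the direction of the free 5-hydroxyl (BnMe3N·ICl2, CaCO3, CH2Cl2–MeOH, rt) to 7-O-benzyl-6-iodoacacetin F4. Coupling of F1 with F4 (Pd(OAc)2, SPhos, K3PO4, toluene–H2O, 100 °C) should give the 7-O-benzyl-5''-O-methyl biflavone F5. BCl3 (CH2Cl2, −78 to 0 °C) then removes the benzyl group and the chelated 5''-methyl group, and the route is rejoined at target 23.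

Step 8. Regiocontrol between the two carbons ortho to the hydroxyl may erode, and the silyl group may be lost to boron fluoride species before the C–C bond is made. Loss after acetylation would be harmless, because the group has by then done its steering. The fallback replaces Lewis-acid acylation and the diketone sequence by halogenation and a palladium-catalysed carbonylative annulation. It sets out from phenol 16, which is iodinated without any Lewis acid (NIS, CH2Cl2, −40 °C). The large electrophile should be more sensitive to the bulk of the silyl ether and should give 8-[2-ethoxy-4-hydroxy-3-iodo-6-(triisopropylsilyloxy)phenyl]-5,7-dimethoxy-2-(4-methoxyphenyl)chromen-4-one F6. Reaction of F6 with purchased 4-ethynylanisole F7 under CO (PdCl2(PPh3)2, CO 1 atm, Et2NH, 80 °C) proceeds by carbonylative Sonogashira coupling, conjugate addition of the amine and 6-endo closure by the phenol. This builds ring C in one operation and rejoins the route at 21, by-passing 18 and 20.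

Step 4. Dimerisation or amine-induced oligomerisation of the arylketene may outrun the cycloaddition. The fallback exchanges the roles of the partners, so that unit 2 carries the ynol ether and a small, highly reactive ketene is added to it. It sets out from iodide 2. Ethoxyacetylene 6 is metallated (n-BuLi, then ZnCl2, THF, −78 to 0 °C) to (ethoxyethynyl)zinc chloride F8. F8 is coupled with 2 (Pd(PPh3)4, THF, 50 °C, Negishi coupling) to 8-(ethoxyethynyl)-5,7-dimethoxy-2-(4-methoxyphenyl)chromen-4-one F9. Dichloroketene F10, generated from Cl3CCOCl and Zn in Et2O–DME, adds with its carbonyl carbon to the aryl-bearing alkyne carbon to give 2-Fl-4,4-dichloro-3-ethoxycyclobut-2-en-1-one F11. Reductive dechlorination (Zn, AcOH, TMEDA, EtOH, rt) gives 2-Fl-3-ethoxycyclobut-2-en-1-one F12. Hydrolysis as in step 5 (aq. HCl, THF) rejoins the route at 10, by-passing 4, 5 and 9.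

Further compounds
F1 | step 7 | 5,7-dimethoxy-2-(4-methoxyphenyl)-8-(4,4,5,5-tetramethyl-1,3,2-dioxaborolan-2-yl)chromen-4-one | COc1ccc(-c2cc(=O)c3c(OC)cc(OC)c(B4OC(C)(C)C(C)(C)O4)c3o2)cc1
F2 | step 7 | acacetin, 5,7-dihydroxy-2-(4-methoxyphenyl)chromen-4-one (purchased) | COc1ccc(-c2cc(=O)c3c(O)cc(O)cc3o2)cc1
F3 | step 7 | 7-benzyloxy-5-hydroxy-2-(4-methoxyphenyl)chromen-4-one | COc1ccc(-c2cc(=O)c3c(O)cc(OCc4ccccc4)cc3o2)cc1
F4 | step 7 | 7-benzyloxy-5-hydroxy-6-iodo-2-(4-methoxyphenyl)chromen-4-one | COc1ccc(-c2cc(=O)c3c(O)c(I)c(OCc4ccccc4)cc3o2)cc1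
F5 | step 7 | 7-benzyloxy-6-[5,7-dimethoxy-2-(4-methoxyphenyl)-4-oxochromen-8-yl]-5-hydroxy-2-(4-methoxyphenyl)chromen-4-one | COc1ccc(-c2cc(=O)c3c(O)c(-c4c(OC)cc(OC)c5c(=O)cc(-c6ccc(OC)cc6)oc45)c(OCc4ccccc4)cc3o2)cc1
F6 | step 8 | 8-[2-ethoxy-4-hydroxy-3-iodo-6-(triisopropylsilyloxy)phenyl]-5,7-dimethoxy-2-(4-methoxyphenyl)chromen-4-one | CCOc1c(I)c(O)cc(O[Si](C(C)C)(C(C)C)C(C)C)c1-c1c(OC)cc(OC)c2c(=O)cc(-c3ccc(OC)cc3)oc12
F7 | step 8 | 4-ethynylanisole (purchased) | C#Cc1ccc(OC)cc1
F8 | step 4 | (ethoxyethynyl)zinc chloride | CCOC#C[Zn]Cl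
F9 | step 4 | 8-(ethoxyethynyl)-5,7-dimethoxy-2-(4-methoxyphenyl)chromen-4-one | COc1ccc(-c2cc(=O)c3c(OC)cc(OC)c(C#COCC)c3o2)cc1
F10 | step 4 | dichloroketene | O=C=C(Cl)Cl
F11 | step 4 | 4,4-dichloro-2-[5,7-dimethoxy-2-(4-methoxyphenyl)-4-oxochromen-8-yl]-3-ethoxycyclobut-2-en-1-one | COc1ccc(-c2cc(=O)c3c(OC)cc(OC)c(C4=C(OCC)C(Cl)(Cl)C4=O)c3o2)cc1
F12 | step 4 | 2-[5,7-dimethoxy-2-(4-methoxyphenyl)-4-oxochromen-8-yl]-3-ethoxycyclobut-2-en-1-one | COc1ccc(-c2cc(=O)c3c(OC)cc(OC)c(C4=C(OCC)CC4=O)c3o2)cc1
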